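**Retrosynthetic overview**

1. Target 28 is a cis-fused 1,2-dioxane/γ-lactone (2,3,7-trioxabicyclo[4.3.0]nonan-8-one: dioxane C1–O2–O3–C4–C5–C6, lactone C6–O7–C8(=O)–C9–C1) with its side chain on the peroxy-quaternary carbon C4. The C4–CH2 bond is cut to a cyclic peroxycarbenium ion (from methoxy peroxyketal 10) and the side chain as dialkylzinc 26.
2. Enabling feature: C4 carries peroxide oxygen O3 and, once the side chain is removed, is at the ketone oxidation level. C4=O3+ can therefore be generated inside the rigid cis-fused bicycle, whose C6 centre (lactone O7 pseudo-axial, methyl pseudo-equatorial) fixes the face of attack.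
3. 10 comes from butenolide ketone 8 by perhydrolysis (O3–C4) and 6-exo oxa-Michael closure (O2–C1). Ring order: temporary dioxolanone (steps 1–3), γ-lactone (step 5), 1,2-dioxane (step 8).
4. 8 comes from (R)-lactic acid: allylation with self-regeneration of the stereocentre sets C6, which relays C1 (step 8) and C4 (step 20); butenolide annulation and Wacker oxidation complete it.
5. 26 comes from iodide 25: the methyl stereocentre is bought as (S)-3-bromo-2-methylpropan-1-ol; allylation/ozonolysis gives aldehyde 16, joined by Julia–Kocienski olefination to sulfone 21 (from a Johnson–Claisen ester).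

Key step: step 20

Remark: ring locants below are those of the 2,3,7-trioxabicyclo[4.3.0]nonane skeleton of 10, 27 and 28; 9 and 10 are carried as mixtures of epimers at the peroxyketal carbon, which becomes planar in step 20.

**Route**

Step 1
Reactants: 1 (R)-lactic acid
Product: 2 (2R,5R)-2-tert-butyl-5-methyl-1,3-dioxolan-4-one
Conditions: t-BuCHO, TsOH (cat.), H2SO4 (cat.), pentane, reflux (Dean–Stark); crystallisation at −78 °C
Reagents that add atoms: pivalaldehyde, CC(C)(C)C=O
Why: Acid-catalysed acetalisation of the α-hydroxy acid should give mainly the cis-dioxolanone, purified by crystallisation, so that the lactate stereocentre is copied onto the acetal carbon before it is planarised.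

Step 2
Reactants: 2 (2R,5R)-2-tert-butyl-5-methyl-1,3-dioxolan-4-one
Product: 4 (2R,5S)-2-tert-butyl-5-methyl-5-(prop-2-en-1-yl)-1,3-dioxolan-4-one, via lithium enolate 3 (not isolated)
Conditions: LDA, THF, −78 °C; allyl bromide, −78 → −30 °C
Reagents that add atoms: allyl bromide, C=CCBr
Why: Enolate alkylation with self-regeneration of the stereocentre: the tert-butyl group on the acetal carbon blocks one face of the planar enolate, so allyl bromide enters trans to it and sets the quaternary carbon (C6 of 28) with net retention of the lactic acid configuration.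

Step 3
Reactants: 4 (2R,5S)-2-tert-butyl-5-methyl-5-(prop-2-en-1-yl)-1,3-dioxolan-4-one
Product: 5 (2S)-2-methylpent-4-ene-1,2-diol
Conditions: LiAlH4, Et2O, 0 °C → rt
Reagents that add atoms: none
Why: Hydride reduction of the acylal-type lactone should release the diol and pivalaldehyde (reduced to neopentyl alcohol) without touching the quaternary stereocentre or the alkene.

Step 4
Reactants: 5 (2S)-2-methylpent-4-ene-1,2-diol
Product: 6 (2S)-2-hydroxy-2-methylpent-4-enal
Conditions: SO3·pyridine, DMSO, Et3N, CH2Cl2, 0 °C; used crude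
Reagents that add atoms: none
Why: Parikh–Doering oxidation acts only on the primary alcohol (the tertiary hydroxyl cannot be oxidised and no glycol cleavage is expected), and the aldehyde has no α-hydrogen, so the stereocentre cannot epimerise.

Step 5
Reactants: 6 (2S)-2-hydroxy-2-methylpent-4-enal
Product: 7 (5S)-5-methyl-5-(prop-2-en-1-yl)furan-2(5H)-one
Conditions: Ph3P=C=C=O, toluene, 80 °C
Reagents that add atoms: (triphenylphosphoranylidene)ketene, O=C=C=P(c1ccccc1)(c1ccccc1)c1ccccc1
Why: The tertiary hydroxyl adds to the ketene to give an ester-stabilised ylide, which closes the γ-lactone by intramolecular Wittig reaction with the adjacent aldehyde; the five-membered ring enforces the cis-alkene.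

Step 6
Reactants: 7 (5S)-5-methyl-5-(prop-2-en-1-yl)furan-2(5H)-one
Product: 8 (5S)-5-methyl-5-(2-oxopropyl)furan-2(5H)-one
Conditions: PdCl2 (cat.), CuCl, O2 (1 atm), DMF/H2O, rt
Reagents that add atoms: water, O
Why: Wacker–Tsuji oxidation by Markovnikov hydroxypalladation of the terminal alkene should give the methyl ketone, the electron-poor butenolide double bond being inert.

Step 7
Reactants: 8 (5S)-5-methyl-5-(2-oxopropyl)furan-2(5H)-one
Product: 9 (5S)-5-(2-hydroperoxy-2-methoxypropyl)-5-methylfuran-2(5H)-one
Conditions: H2O2·urea, Sc(OTf)3 (cat.), MeOH, rt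
Reagents that add atoms: hydrogen peroxide (as urea adduct), OO; methanol, CO
Why: Lewis acid-catalysed perhydrolysis/ketalisation of the methyl ketone in methanol should give the α-methoxy hydroperoxide (both epimers at the ketal carbon, which is of no consequence), the conjugated lactone being unreactive towards hydrogen peroxide without base.

Step 8
Reactants: 9 (5S)-5-(2-hydroperoxy-2-methoxypropyl)-5-methylfuran-2(5H)-one
Product: 10 (1S,6S)-4-methoxy-4,6-dimethyl-2,3,7-trioxabicyclo[4.3.0]nonan-8-one
Conditions: Et2NH (cat.), CF3CH2OH, rt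
Reagents that add atoms: none
Why: Amine-mediated intramolecular oxa-Michael addition of the hydroperoxide to the butenolide (6-exo-trig) closes the 1,2-dioxane; the three-atom tether on C6 can reach the β-carbon only on its own face, so C1 is set cis-fused by substrate control.

Step 9
Reactants: 11 (2S)-3-bromo-2-methylpropan-1-ol
Product: 12 [(2S)-3-bromo-2-methylpropoxy](tert-butyl)dimethylsilane
Conditions: TBSCl, imidazole, CH2Cl2, rt
Reagents that add atoms: tert-butyldimethylsilyl chloride, CC(C)(C)[Si](C)(C)Cl
Why: Standard silylation protects the primary alcohol for the organometallic steps; the stereocentre is not involved.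

Step 10
Reactants: 12 [(2S)-3-bromo-2-methylpropoxy](tert-butyl)dimethylsilane
Product: 14 tert-butyldimethyl{[(2R)-2-methylhex-5-en-1-yl]oxy}silane, via Grignard reagent 13 (not isolated)
Conditions: Mg, THF, 45 °C; allyl bromide, CuI (cat.), 0 °C → rt
Reagents that add atoms: allyl bromide, C=CCBr
Why: Grignard formation from the primary bromide and copper-catalysed coupling with allyl bromide (SN2 and SN2′ paths give the same product) extends the chain by three carbons; the stereocentre β to magnesium is configurationally stable.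

Step 11
Reactants: 14 tert-butyldimethyl{[(2R)-2-methylhex-5-en-1-yl]oxy}silane
Product: 16 (4R)-5-[(tert-butyldimethylsilyl)oxy]-4-methylpentanal, via ozonide 15 (not isolated)
Conditions: O3, CH2Cl2, −78 °C; PPh3, −78 °C → rt
Reagents that add atoms: ozone, [O-][O+]=O
Why: Ozonolysis with reductive work-up cleaves the terminal alkene to the aldehyde; the silyl ether survives and the stereocentre, γ to the carbonyl, cannot epimerise.

Step 12
Reactants: 17 1-phenylprop-2-en-1-ol (racemic)
Product: 18 ethyl (4E)-5-phenylpent-4-enoate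
Conditions: MeC(OEt)3, EtCO2H (cat.), 140 °C (−EtOH)
Reagents that add atoms: triethyl orthoacetate, CCOC(C)(OCC)OCC
Why: Johnson–Claisen rearrangement through a chair transition state with phenyl pseudo-equatorial should give the (E)-styrene, the future 9,10-double bond of the side chain.

Step 13
Reactants: 18 ethyl (4E)-5-phenylpent-4-enoate
Product: 19 (4E)-5-phenylpent-4-en-1-ol
Conditions: LiAlH4, Et2O, 0 °C
Reagents that add atoms: none
Why: Ester reduction to the primary alcohol; an isolated styrene is not reduced by LiAlH4.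

Step 14
Reactants: 19 (4E)-5-phenylpent-4-en-1-ol
Product: 20 1-phenyl-5-{[(4E)-5-phenylpent-4-en-1-yl]sulfanyl}-1H-tetrazole
Conditions: 1-phenyl-1H-tetrazole-5-thiol, PPh3, DIAD, THF, 0 °C → rt
Reagents that add atoms: 1-phenyl-1H-tetrazole-5-thiol, Sc1nnnn1-c1ccccc1
Why: Mitsunobu reaction of the primary alcohol with the acidic heteroaryl thiol gives the sulfide by SN2 at CH2.

Step 15
Reactants: 20 1-phenyl-5-{[(4E)-5-phenylpent-4-en-1-yl]sulfanyl}-1H-tetrazole
Product: 21 1-phenyl-5-{[(4E)-5-phenylpent-4-en-1-yl]sulfonyl}-1H-tetrazole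
Conditions: (NH4)6Mo7O24·4H2O (cat.), 30% H2O2, EtOH, 0 °C → rt
Reagents that add atoms: hydrogen peroxide, OO
Why: Molybdate-catalysed oxidation takes the sulfide to the sulfone and should leave the styrene unepoxidised.

Step 16
Reactants: 21 1-phenyl-5-{[(4E)-5-phenylpent-4-en-1-yl]sulfonyl}-1H-tetrazole; 16 (4R)-5-[(tert-butyldimethylsilyl)oxy]-4-methylpentanal
Product: 23 tert-butyldimethyl{[(2R,5E,9E)-2-methyl-10-phenyldeca-5,9-dien-1-yl]oxy}silane, via potassium sulfonyl carbanion 22 (not isolated)
Conditions: KHMDS, DME, −60 °C; 16, −60 °C → rt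
Reagents that add atoms: none
Why: Julia–Kocienski olefination (carbanion addition to the aldehyde, Smiles rearrangement, loss of SO2 and tetrazololate); the potassium counter-ion in DME favours the anti adduct and hence the (E)-5,6-alkene.

Step 17
Reactants: 23 tert-butyldimethyl{[(2R,5E,9E)-2-methyl-10-phenyldeca-5,9-dien-1-yl]oxy}silane
Product: 24 (2R,5E,9E)-2-methyl-10-phenyldeca-5,9-dien-1-ol
Conditions: TBAF, THF, 0 °C → rt
Reagents that add atoms: none
Why: Fluoride cleaves the silyl ether; nothing else in the molecule is fluoride-labile.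

Step 18
Reactants: 24 (2R,5E,9E)-2-methyl-10-phenyldeca-5,9-dien-1-ol
Product: 25 [(1E,5E,9R)-10-iodo-9-methyldeca-1,5-dien-1-yl]benzene
Conditions: I2, PPh3, imidazole, CH2Cl2, 0 °C → rt
Reagents that add atoms: iodine, II
Why: Appel-type iodination through the alkoxyphosphonium salt (SN2 at the CH2 group); the neighbouring stereocentre is not a reacting centre and the alkenes should not add iodine under these buffered conditions.

Step 19
Reactants: 25 [(1E,5E,9R)-10-iodo-9-methyldeca-1,5-dien-1-yl]benzene
Product: 26 bis[(2R,5E,9E)-2-methyl-10-phenyldeca-5,9-dien-1-yl]zinc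
Conditions: Et2Zn (neat, excess), CuI (cat.), 50 °C; volatiles removed at 50 °C/0.1 mmHg; residue taken up in CH2Cl2
Reagents that add atoms: diethylzinc, CC[Zn]CC
Why: Copper-catalysed iodine–zinc exchange of the primary iodide, driven to the dialkylzinc by distilling off iodoethane and excess diethylzinc, gives a salt-free sp3 nucleophile; the internal alkenes and the β-stereocentre are unaffected.

Step 20
Reactants: 10 (1S,6S)-4-methoxy-4,6-dimethyl-2,3,7-trioxabicyclo[4.3.0]nonan-8-one; 26 bis[(2R,5E,9E)-2-methyl-10-phenyldeca-5,9-dien-1-yl]zinc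
Product: 28 (1S,4R,6S)-4,6-dimethyl-4-[(2R,5E,9E)-2-methyl-10-phenyldeca-5,9-dien-1-yl]-2,3,7-trioxabicyclo[4.3.0]nonan-8-one, via peroxycarbenium triflate 27 (not isolated)
Conditions: 26 (1.3 equiv), TMSOTf (1.2 equiv), CH2Cl2, −78 → −40 °C
Reagents that add atoms: none
Why: Proposed new method: TMSOTf removes the methoxy group of 10 as MeOSiMe3 to give the cyclic peroxycarbenium ion 27 (C4=O3+), to which the dialkylzinc transfers one primary alkyl group in an SE2-type step, forming the C4–CH2 bond without touching the O2–O3 bond. The closest known reaction types are the Lewis acid-mediated substitution of alkoxy-1,2-dioxolanes and other peroxyketals by allylsilanes and silyl enol ethers through peroxycarbenium ions, and the Lewis acid-promoted alkylation of cyclic oxocarbenium ions by dialkylzinc and alkylaluminium reagents, which is known even for trioxane-type lactol derivatives carrying a peroxide bridge; new here is the pairing of an sp3 zinc nucleophile with a peroxycarbenium ion. No ring is closed in this step; the two rings of 10 act as the stereochemical template. The new quaternary stereocentre C4 is substrate-controlled: in the favoured half-chair of 27 the lactone oxygen O7 on C6 is pseudo-axial while the C6 methyl group and the C1–C9 bond are pseudo-equatorial, and chair-like axial attack on C4 occurs syn to O7 (the opposite face would require a twist-boat or, in the inverted half-chair, a syn-diaxial clash with the C6 methyl group), which places the side chain cis to O7 and the two methyl groups cis, as in 28. The step needs C-alkylation to outrun peroxide reduction, β-hydride transfer and capture of the cation by the side-chain alkenes; this should be secured by the low reducing power of dialkylzincs towards hindered dialkyl peroxides at −78 °C, by the zinc–carbon bond being a far better nucleophile than a 1,2-disubstituted alkene or a β-alkylstyrene, and by generating the ion only in the presence of excess 26.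

**Compound list**

1 | (R)-lactic acid | C[C@@H](O)C(=O)O | starting material
2 | (2R,5R)-2-tert-butyl-5-methyl-1,3-dioxolan-4-one | C[C@H]1O[C@@H](C(C)(C)C)OC1=O | intermediate
3 | lithium (2R)-2-tert-butyl-5-methyl-1,3-dioxol-4-olate (enolate of 2) | CC1=C([O-])O[C@H](C(C)(C)C)O1.[Li+] | intermediate
4 | (2R,5S)-2-tert-butyl-5-methyl-5-(prop-2-en-1-yl)-1,3-dioxolan-4-one | C[C@@]1(CC=C)O[C@@H](C(C)(C)C)OC1=O | intermediate
5 | (2S)-2-methylpent-4-ene-1,2-diol | C[C@@](CC=C)(O)CO | intermediate
6 | (2S)-2-hydroxy-2-methylpent-4-enal | C[C@@](CC=C)(O)C=O | intermediate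
7 | (5S)-5-methyl-5-(prop-2-en-1-yl)furan-2(5H)-one | C[C@@]1(CC=C)OC(=O)C=C1 | intermediate
8 | (5S)-5-methyl-5-(2-oxopropyl)furan-2(5H)-one | C[C@@]1(CC(C)=O)OC(=O)C=C1 | intermediate
9 | (5S)-5-(2-hydroperoxy-2-methoxypropyl)-5-methylfuran-2(5H)-one (both epimers at the ketal carbon) | COC(C)(OO)C[C@]1(C)OC(=O)C=C1 | intermediate
10 | (1S,6S)-4-methoxy-4,6-dimethyl-2,3,7-trioxabicyclo[4.3.0]nonan-8-one (both epimers at C4) | COC1(C)C[C@]2(C)OC(=O)C[C@@H]2OO1 | intermediate
11 | (2S)-3-bromo-2-methylpropan-1-ol | C[C@H](CBr)CO | starting material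
12 | [(2S)-3-bromo-2-methylpropoxy](tert-butyl)dimethylsilane | C[C@H](CBr)CO[Si](C)(C)C(C)(C)C | intermediate
13 | bromo{(2S)-3-[(tert-butyldimethylsilyl)oxy]-2-methylpropyl}magnesium | C[C@H](C[Mg]Br)CO[Si](C)(C)C(C)(C)C | intermediate
14 | tert-butyldimethyl{[(2R)-2-methylhex-5-en-1-yl]oxy}silane | C[C@H](CCC=C)CO[Si](C)(C)C(C)(C)C | intermediate
15 | tert-butyldimethyl{[(2R)-2-methyl-4-(1,2,4-trioxolan-3-yl)butyl]oxy}silane (ozonide) | C[C@H](CCC1OCOO1)CO[Si](C)(C)C(C)(C)C | intermediate
16 | (4R)-5-[(tert-butyldimethylsilyl)oxy]-4-methylpentanal | C[C@H](CCC=O)CO[Si](C)(C)C(C)(C)C | intermediate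
17 | 1-phenylprop-2-en-1-ol (racemic) | C=CC(O)c1ccccc1 | starting material
18 | ethyl (4E)-5-phenylpent-4-enoate | CCOC(=O)CC/C=C/c1ccccc1 | intermediate
19 | (4E)-5-phenylpent-4-en-1-ol | OCCC/C=C/c1ccccc1 | intermediate
20 | 1-phenyl-5-{[(4E)-5-phenylpent-4-en-1-yl]sulfanyl}-1H-tetrazole | C(CC/C=C/c1ccccc1)Sc1nnnn1-c1ccccc1 | intermediate
21 | 1-phenyl-5-{[(4E)-5-phenylpent-4-en-1-yl]sulfonyl}-1H-tetrazole | O=S(=O)(CCC/C=C/c1ccccc1)c1nnnn1-c1ccccc1 | intermediate
22 | potassium salt of the α-sulfonyl carbanion of 21 | [K+].[CH-](CC/C=C/c1ccccc1)S(=O)(=O)c1nnnn1-c1ccccc1 | intermediate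
23 | tert-butyldimethyl{[(2R,5E,9E)-2-methyl-10-phenyldeca-5,9-dien-1-yl]oxy}silane | C[C@H](CC/C=C/CC/C=C/c1ccccc1)CO[Si](C)(C)C(C)(C)C | intermediate
24 | (2R,5E,9E)-2-methyl-10-phenyldeca-5,9-dien-1-ol | C[C@H](CC/C=C/CC/C=C/c1ccccc1)CO | intermediate
25 | [(1E,5E,9R)-10-iodo-9-methyldeca-1,5-dien-1-yl]benzene | C[C@H](CC/C=C/CC/C=C/c1ccccc1)CI | intermediate
26 | bis[(2R,5E,9E)-2-methyl-10-phenyldeca-5,9-dien-1-yl]zinc | C[C@H](CC/C=C/CC/C=C/c1ccccc1)C[Zn]C[C@H](C)CC/C=C/CC/C=C/c1ccccc1 | intermediate
27 | (1S,6S)-4,6-dimethyl-8-oxo-2,3,7-trioxabicyclo[4.3.0]non-3-en-3-ium trifluoromethanesulfonate | CC1=[O+]O[C@H]2CC(=O)O[C@@]2(C)C1.[O-]S(=O)(=O)C(F)(F)F | intermediate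
28 | (1S,4R,6S)-4,6-dimethyl-4-[(2R,5E,9E)-2-methyl-10-phenyldeca-5,9-dien-1-yl]-2,3,7-trioxabicyclo[4.3.0]nonan-8-one | C[C@H](CC/C=C/CC/C=C/c1ccccc1)C[C@]1(C)C[C@]2(C)OC(=O)C[C@@H]2OO1 | target

**Step count and risks**

Total step count: 20. Longest linear sequence: 9 steps (steps 1–8 and 20, from (R)-lactic acid); the side-chain branch (steps 9–11 and 16–20) has 8.

Steps most likely to fail:

1. Step 20 (proposed new method). Alkyl transfer from zinc may be slower than β-hydride delivery from the β-branched alkyl group, than Lewis acid-induced heterolysis of the O–O bond in the cation, or than attack of the organometallic on peroxide oxygen. Facial control may also erode if a twist-boat pathway competes. Fallback with known reaction types only, setting out from 2 (using 26) and coming back at 28: enolate 3 is alkylated with 2,3-dibromopropene to (2R,5S)-5-(2-bromoprop-2-en-1-yl)-2-tert-butyl-5-methyl-1,3-dioxolan-4-one F1. This is taken through the same three operations as 4 (LiAlH4; SO3·pyridine/DMSO; (triphenylphosphoranylidene)ketene) via (2S)-4-bromo-2-methylpent-4-ene-1,2-diol F2 and (2S)-4-bromo-2-hydroxy-2-methylpent-4-enal F3 to (5S)-5-(2-bromoprop-2-en-1-yl)-5-methylfuran-2(5H)-one F4. Negishi coupling of F4 with 26 (Pd(dppf)Cl2, THF, 50 °C) would form the same carbon–carbon bond at an sp2 carbon and give (5S)-5-methyl-5-[(4R,7E,11E)-4-methyl-2-methylidene-12-phenyldodeca-7,11-dien-1-yl]furan-2(5H)-one F5. Mukaiyama–Isayama hydroperoxysilylation (Co(thd)2, O2, Et3SiH) should then give (5S)-5-[(4R,7E,11E)-2,4-dimethyl-12-phenyl-2-(triethylsilylperoxy)dodeca-7,11-dien-1-yl]-5-methylfuran-2(5H)-one F6 as both epimers. Fluoride desilylation gives (5S)-5-[(4R,7E,11E)-2-hydroperoxy-2,4-dimethyl-12-phenyldodeca-7,11-dien-1-yl]-5-methylfuran-2(5H)-one F7, and Et2NH in CF3CH2OH closes the dioxane by the oxa-Michael addition of step 8 to give 28 and its C4 epimer, to be separated by chromatography. The price is the loss of stereocontrol at C4 and the need to stop the cobalt step at partial conversion so that the styrene is spared.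

2. Step 16. The addition of carbanion 22 to the unbranched aldehyde may not be anti-selective enough, so that some (Z)-5,6-isomer forms and is carried on as a hard-to-separate impurity. Fallback, setting out from 16 and coming back at 23: vinylmagnesium bromide adds to 16 to give (6R)-7-[(tert-butyldimethylsilyl)oxy]-6-methylhept-1-en-3-ol F8 (both carbinol epimers). Johnson–Claisen rearrangement with triethyl orthoacetate gives ethyl (4E,8R)-9-[(tert-butyldimethylsilyl)oxy]-8-methylnon-4-enoate F9, the alkene geometry being set by the chair transition state. DIBAL-H at −78 °C gives (4E,8R)-9-[(tert-butyldimethylsilyl)oxy]-8-methylnon-4-enal F10, and Horner–Wadsworth–Emmons reaction with diethyl benzylphosphonate (NaH, THF) installs the styrene terminus of 23. Compounds 17–22 are then not needed.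

3. Step 5. The α-hydroxy aldehyde may oligomerise through hemiacetal formation faster than its hindered tertiary hydroxyl is acylated by the ketene ylide. Fallback, setting out from 6 and coming back at 7: Z-selective Horner–Wadsworth–Emmons (Still–Gennari) olefination with methyl bis(2,2,2-trifluoroethyl)phosphonoacetate (KHMDS, 18-crown-6, THF, −78 °C) gives methyl (2Z,4S)-4-hydroxy-4-methylhepta-2,6-dienoate F11, which lactonises to 7 on warming with a trace of acid (PPTS, CH2Cl2). The carbon–carbon double bond is thus made first, intermolecularly, and the ring is closed by acylation.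

Further compounds
F1 | step 20 | (2R,5S)-5-(2-bromoprop-2-en-1-yl)-2-tert-butyl-5-methyl-1,3-dioxolan-4-one | C[C@@]1(CC(Br)=C)O[C@@H](C(C)(C)C)OC1=O
F2 | step 20 | (2S)-4-bromo-2-methylpent-4-ene-1,2-diol | C[C@@](CC(Br)=C)(O)CO
F3 | step 20 | (2S)-4-bromo-2-hydroxy-2-methylpent-4-enal | C[C@@](CC(Br)=C)(O)C=O
F4 | step 20 | (5S)-5-(2-bromoprop-2-en-1-yl)-5-methylfuran-2(5H)-one | C[C@@]1(CC(Br)=C)OC(=O)C=C1
F5 | step 20 | (5S)-5-methyl-5-[(4R,7E,11E)-4-methyl-2-methylidene-12-phenyldodeca-7,11-dien-1-yl]furan-2(5H)-one | C[C@H](CC/C=C/CC/C=C/c1ccccc1)CC(=C)C[C@]1(C)OC(=O)C=C1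
F6 | step 20 | (5S)-5-[(4R,7E,11E)-2,4-dimethyl-12-phenyl-2-(triethylsilylperoxy)dodeca-7,11-dien-1-yl]-5-methylfuran-2(5H)-one (both epimers at C2 of the chain) | C[C@H](CC/C=C/CC/C=C/c1ccccc1)CC(C)(OO[Si](CC)(CC)CC)C[C@]1(C)OC(=O)C=C1
F7 | step 20 | (5S)-5-[(4R,7E,11E)-2-hydroperoxy-2,4-dimethyl-12-phenyldodeca-7,11-dien-1-yl]-5-methylfuran-2(5H)-one (both epimers at C2 of the chain) | C[C@H](CC/C=C/CC/C=C/c1ccccc1)CC(C)(OO)C[C@]1(C)OC(=O)C=C1
F8 | step 16 | (6R)-7-[(tert-butyldimethylsilyl)oxy]-6-methylhept-1-en-3-ol (both epimers at C3) | C[C@H](CCC(O)C=C)CO[Si](C)(C)C(C)(C)C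
F9 | step 16 | ethyl (4E,8R)-9-[(tert-butyldimethylsilyl)oxy]-8-methylnon-4-enoate | C[C@H](CC/C=C/CCC(=O)OCC)CO[Si](C)(C)C(C)(C)C
F10 | step 16 | (4E,8R)-9-[(tert-butyldimethylsilyl)oxy]-8-methylnon-4-enal | C[C@H](CC/C=C/CCC=O)CO[Si](C)(C)C(C)(C)C
F11 | step 5 | methyl (2Z,4S)-4-hydroxy-4-methylhepta-2,6-dienoate | C[C@@](CC=C)(O)/C=C\C(=O)OC
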